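(The constants used here come from no measurement, and the outcome is calculated.)

Protic impurity takes starting material 20.0 times faster per molar than partner does, and my reckoning grew from that comparison.

    starting material + partner → intermediate + by-product (k1 = 0.14 M⁻¹ s⁻¹)
    intermediate ⇌ target (K2 = 0.36, k2 = 1.3 s⁻¹)
    intermediate ⇌ isomer of the product (K3 = 2.4, k3 = 0.11 s⁻¹)
    starting material + protic impurity → quenched substrate (k4 = 2.8 M⁻¹ s⁻¹)

all flasks: protic impurity 0.243 M

|  | starting material | partner | time | remark |
|---|---|---|---|---|
| north-east | 0.81 M (fed, over 4.00 min) | 0.810 M | 8.0 min | all but starting material at the start; starting material goes in evenly over 4.00 min, the run ends at 8.0 min |
| south | 0.81 M | 0.810 M |  | one stirred flow tank at steady state, fed with the mixture as stated, mean residence time 8.0 min |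
| north | 0.81 M | 0.810 M | 8.0 min | a closed flask charged with all of it at once and left for 8.0 min |
| north-west | 0.81 M | 0.810 M (fed, over 4.00 min) | 8.0 min | a stirred flask in which partner is dosed at a steady rate over 4.00 min without added volume, worked up at 8.0 min |

- the stated concentrations are those of everything mixed, before any reaction; amounts are the same in each set-up
- the feed brings no volume worth counting
- run time (north-east): 8.0 min

1. the set-up with the highest amount of intermediate at the outlet or at the end, in percent of the starting material put in ("none" if the first two lie within 2 percentage points) (north-east / south / north / north-west / none)
2. amount of intermediate at the outlet or at the end, in percent of the starting material put in, north-east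
3. amount of intermediate at the outlet or at the end, in percent of the starting material put in, south
4. amount of intermediate at the outlet or at the end, in percent of the starting material put in, north
5. amount of intermediate at the outlet or at the end, in percent of the starting material put in, north-west

**Opening slope.** I drew the intermediate curve for the north flask, charged at once. It started at 0.0919 M s⁻¹, while the impurity step ran at 0.551 M s⁻¹, 6.00 times faster.

**First knee.** The half-life of starting material against the impurity, charge held, was 1.0 s, shorter than its 0.10 min against partner. So in the north flask I let the impurity take its whole charge, 30.0% of the starting material. That left a pool of 70.0% to pass through partner, with starting material now the limiting reagent.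

**Falling back.** Intermediate feeds target with a forward half-life of 0.53 s and isomer with one of 0.11 min. Since the half-life of starting material against partner, 0.10 min, is close to the latter, I expected the north curve to bend over and approach its level from above.

**The level.** Partner's excess over the pool is 0.243 M, which gives the last of the pool a half-life of 20.4 s, short against 8.0 min. The forward half-life towards isomer, 0.11 min, is short against 8.0 min as well, so I took the north level as the resting share, the fraction of the pool left as intermediate when both isomerisations stand at equilibrium, one over one plus both constants: 26.6%. Multiplied by the pool, it gives 18.6% for the north flask.

**Other vessels.** In the north-east and north-west flasks, 11.8 such half-lives follow the dosing, so I put them at the same 18.6%. I did not solve the south tank; it holds some starting material at steady state, so I placed it a little lower, inside the 2 percentage points margin, and committed to no winner.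

**The result.** The forecast gave 18.6% north-east, 18.3% south, 18.6% north and 18.6% north-west, with best none, holding that “dosing order hardly matters”. The simulation gave 18.6% north-east, 18.3% south, 18.6% north and 18.6% north-west, with best none.

**What stood.** In the north flask, the forward half-life of intermediate towards isomer, 0.11 min, was short against the 8.0 min run, and its forward half-life towards target, 0.53 s, was shorter still. Isomer stood there at 44.7% of the starting material charged, against 2.4 times my 18.6%, or 44.7%. In the south tank at 3 times the residence time, intermediate came to 18.6%, against the resting share 26.6% of my reckoned 70.0% pool, 18.6%.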